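Start from the amounts. Ochre holds 0.10 M of D against 0.105 M of G, so its spare G, the charge of G less the charge of D, is 0.00500 M. Alpha has 0.0550 M spare at the same temperature, and there X falls from 20.0% to 16.3%, while beta and delta, colder and with less spare G, show no such fall.

| flask | D | G | temperature | remark | time |
|---|---|---|---|---|---|
| beta | 0.10 M | 0.105 M | 10 °C | run made earlier |  |
| alpha | 0.050 M | 0.105 M | 25 °C | run made earlier |  |
| delta | 0.075 M | 0.105 M | 10 °C | run made earlier |  |
| ochre | 0.10 M | 0.105 M | 25 °C | everything together at the start | 25 min |
| blue | 0.10 M (fed, over 15 min) | 0.105 M | 25 °C | all else is in the flask from the start; the feed brings no volume worth counting | 25 min |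
| amber | 0.10 M | 0.105 M (fed, over 15 min) | 25 °C | all else is in the flask from the start; the feed brings no volume worth counting | 25 min |
| grey | 0.10 M (fed, over 15 min) | 0.105 M |  | the addition at −5 °C, then warmed to 25 °C; the feed brings no volume worth counting | 25 min |

| run | time / min | X / % |
|---|---|---|
| beta | 4.00 | 23.5 |
| beta | 12.0 | 25.7 |
| beta | 25.0 | 26.7 |
| beta | 40.0 | 26.2 |
| beta | 50.0 | 26.5 |
| alpha | 4.00 | 20.0 |
| alpha | 8.00 | 17.8 |
| alpha | 12.0 | 16.7 |
| alpha | 15.0 | 16.6 |
| alpha | 20.0 | 16.3 |
| delta | 8.00 | 27.8 |
| delta | 15.0 | 27.5 |
| delta | 25.0 | 27.0 |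
| delta | 30.0 | 27.5 |
| delta | 40.0 | 28.0 |

(each reading ± 0.3 percentage points)

* the flask that comes out highest in amount of X, in percent of the D charged, or "all alike" when all lie within 1.5 percentage points (ochre / blue / amber / grey / all alike)
* X at the end, in percent of the D charged, ochre
* X at the end, in percent of the D charged, blue
* X at the end, in percent of the D charged, amber
* X at the end, in percent of the D charged, grey



Work in powers of ten and define the loss coefficient: the decades of X lost per molar of spare G, read from alpha as 1.62 L mol⁻¹. My reckoning for ochre takes alpha's early reading down by that coefficient times ochre's spare G.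

Now ask which numbers must be known well. Take the plateau first: raise it by 0.3 percentage points and my figure for ochre moves 0.033 points, which is less than the scatter of one reading. Next take ochre's spare G: an error of 0.00500 M in it moves my figure 0.36 points, which matters little. The early reading passes into ochre almost point for point, so that is the number to know, and my figure for ochre is 19.6%.

Blue begins with the whole of G spare and ends with 0.00500 M, a mean of 0.0550 M, so I reckon 16.3%. Amber's spare G, the G fed less the D charged, reaches ochre's 0.00500 M at the end of its feed, so I reckon amber equal to ochre. I expect grey, fed cold, to stand highest, though I put no figure on it.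

The forecast differs: it says all alike, with 15.3% for ochre, 15.5% for blue, 15.5% for amber and 16% for grey, reasoning that “If the end state is thermodynamic, the order of addition cannot matter”.

The flasks give 20.4% for ochre, 9.61% for blue, 15.0% for amber and 22.9% for grey, so grey stands highest.

2 G → Z (k = 0.0210 L mol⁻¹ s⁻¹, Ea = 70.0 kJ mol⁻¹); G + X → Q (k = 0.200 L mol⁻¹ s⁻¹, Ea = 57.0 kJ mol⁻¹); D + G → E + X (k = 0.0870 L mol⁻¹ s⁻¹, Ea = 39.0 kJ mol⁻¹); D ⇌ L (K = 1.00, k = 0.00110 s⁻¹, Ea = 77.0 kJ mol⁻¹, ΔH = 1.00 kJ mol⁻¹); G + E ⇌ J, settled at all times (K = 28000 L mol⁻¹, ΔH = −17.0 kJ mol⁻¹); (constants at 25 °C) Ochre lies 0.80 points above my figure, while blue and amber lie 6.7 points and 4.6 points below mine. G is the limiting reagent: ochre ends with 0.224% of its G beside 31.1% of its D. Now take a neighbour of grey, like it but with 0.18 M of G. Its spare G is 0.0800 M, so the coefficient takes grey's figure down to 17.3%. The neighbour ends at 21.7% of X, with D at 25.8% and Q at 36.4%.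

All runs were generated by integration with made-up constants; the scatter is artificial.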